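**Strategy**

Everything rests on cutting the butenolide ring (O1, C2, C3, C4, C5) at C3–C4 and O1–C2. An (R)-3-hydroxy ester then supplies C5 (carrying O1) and C4 (carrying the carboxyl carbon) as its carbinol and α-carbons, and ethyl pyruvate supplies C3, its methyl group and the lactone carbonyl C2; the key step exploits this 1,3-relationship between the C5 oxygen and the C4 carboxyl. In one operation the lithium alkoxide–enolate of the hydroxy ester adds to the pyruvate ketone and the C5 alkoxide closes the lactone. The precursor is tert-butyl (R)-16-(benzyloxy)-3-hydroxyhexadecanoate; the transient centres at C3 and C4 are later erased by dehydration to the C3=C4 alkene.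

Key step: step 5

Remarks on the chemistry:
- Atom labels O1 and C2–C5 refer to the butenolide of the target (C2 lactone carbonyl, C3 methyl-bearing, C4 carboxyl-bearing, C5 chain-bearing). Compound names use systematic oxolane locants.
- The chelated dianion is assumed to react in its usual anti sense. Once the ring is closed through the pyruvate carbon, this corresponds to the lactone with the C4 ester cis to the C5 chain ((2R,3S) in oxolane locants). The trans isomer would arise only by later epimerisation at C4.
- C4 is epimerisable and both C3 and C4 become sp2 in step 8, so every diastereomer of 11–14 converges on 15.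

**Route**

Step 1
Reactants: 1 1,14-tetradecanediol
Product: 2 14-(benzyloxy)tetradecan-1-ol
Conditions: 1 (3 equiv), NaH (1 equiv), BnBr (1 equiv), Bu4NI (cat.), THF–DMF, 0 to 50 °C
Reagents that add atoms: benzyl bromide, BrCc1ccccc1
Why: Williamson etherification of the mono-alkoxide, with the diol in excess so that dialkylation stays low and unreacted diol can be recovered.

Step 2
Reactants: 2 14-(benzyloxy)tetradecan-1-ol
Product: 3 14-(benzyloxy)tetradecanoic acid
Conditions: TEMPO (0.2 equiv), PhI(OAc)2 (2.2 equiv), MeCN–CH2Cl2–H2O, rt
Reagents that add atoms: water, O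
Why: TEMPO-catalysed oxidation with PhI(OAc)2 as terminal oxidant takes the primary alcohol through the aldehyde hydrate to the acid and leaves the benzyl ether untouched.

Step 3
Reactants: 3 14-(benzyloxy)tetradecanoic acid; 4 Meldrum's acid (2,2-dimethyl-1,3-dioxane-4,6-dione)
Product: 6 tert-butyl 16-(benzyloxy)-3-oxohexadecanoate, via acyl Meldrum's acid 5 (not isolated)
Conditions: DCC, DMAP, CH2Cl2, 0 °C to rt; filtration, aq KHSO4 wash, concentration; then t-BuOH, toluene, 90 °C
Reagents that add atoms: tert-butanol, CC(C)(C)O
Why: Carbodiimide-mediated C-acylation of Meldrum's acid, then thermal loss of acetone and CO2 to an acylketene that tert-butanol traps as the β-keto ester (Meldrum's acid homologation).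

Step 4
Reactants: 6 tert-butyl 16-(benzyloxy)-3-oxohexadecanoate
Product: 7 tert-butyl (R)-16-(benzyloxy)-3-hydroxyhexadecanoate
Conditions: H2 (50 bar), RuCl2[(R)-BINAP] (0.5 mol %), MeOH–CH2Cl2, 40 °C
Reagents that add atoms: none
Why: Noyori asymmetric hydrogenation, in which the chelated β-keto ester receives hydride on the face dictated by the (R)-ligand to give the (R)-carbinol, the sense established for 3-oxoalkanoates; benzyl ether and tert-butyl ester are inert to the homogeneous ruthenium catalyst.

Step 5
Reactants: 7 tert-butyl (R)-16-(benzyloxy)-3-hydroxyhexadecanoate; 8 ethyl pyruvate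
Product: 11 tert-butyl (2R,3S)-2-[13-(benzyloxy)tridecyl]-4-hydroxy-4-methyl-5-oxooxolane-3-carboxylate (both epimers at the carbinol carbon), via dilithium alkoxide enolate 9 (not isolated), via open-chain dilithium aldolate 10 (not isolated)
Conditions: LiN(iPr)2 (2.2 equiv, from iPr2NH and n-BuLi), THF, −78 to −20 °C; 8 (1.5 equiv), −78 °C, then to 0 °C; AcOH quench
Reagents that add atoms: none
Why: Two equivalents of LiN(iPr)2 turn 7 into the lithium-bridged alkoxide–enolate 9, which cannot undergo β-elimination because the β-oxygen is already an alkoxide; its enolate carbon (future C4) attacks the ketone carbonyl of 8 to form C3–C4, and on warming the C5 alkoxide of aldolate 10 expels ethoxide from the pyruvate ester to form O1–C2. The closest known reaction type is the Fráter–Seebach dianion aldol addition of 3-hydroxy esters, followed by the ordinary lactonisation of a γ-oxido ester. The lactone ring closes in the 5-exo-trig mode, by acyl substitution at the trigonal ester carbon. C5 is untouched and stays R; at C4 the six-membered lithium chelate makes the pyruvate enter on the face opposite the C5 chain (1,2-induction by the carbinol centre), which after closure places the tert-butyl ester cis to the chain, whereas C3 is formed without useful control. The step needs ketone addition to win over proton abstraction from the pyruvate methyl group and over attack at the pyruvate ester, and the high electrophilicity of the α-keto carbonyl at −78 °C secures this, while the tert-butyl ester suppresses self-condensation and the alternative four-membered lactone.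

Step 6
Reactants: 11 tert-butyl (2R,3S)-2-[13-(benzyloxy)tridecyl]-4-hydroxy-4-methyl-5-oxooxolane-3-carboxylate
Product: 12 tert-butyl (2R,3S)-4-hydroxy-2-(13-hydroxytridecyl)-4-methyl-5-oxooxolane-3-carboxylate
Conditions: H2 (1 atm), 10% Pd/C, EtOAc, rt
Reagents that add atoms: none
Why: Heterogeneous hydrogenolysis of the benzylic C–O bond; the saturated lactone, tertiary alcohol and tert-butyl ester are unaffected, and no alkene is present at this stage.

Step 7
Reactants: 12 tert-butyl (2R,3S)-4-hydroxy-2-(13-hydroxytridecyl)-4-methyl-5-oxooxolane-3-carboxylate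
Product: 13 tert-butyl (2R,3S)-2-(13-acetoxytridecyl)-4-hydroxy-4-methyl-5-oxooxolane-3-carboxylate
Conditions: Ac2O (1.5 equiv), pyridine, CH2Cl2, 0 °C to rt
Reagents that add atoms: acetic anhydride, CC(=O)OC(C)=O
Why: Acylation with Ac2O and pyridine is selective for the unhindered primary hydroxyl, since the tertiary α-hydroxy lactone does not react without a nucleophilic catalyst.

Step 8
Reactants: 13 tert-butyl (2R,3S)-2-(13-acetoxytridecyl)-4-hydroxy-4-methyl-5-oxooxolane-3-carboxylate
Product: 15 tert-butyl (2R)-2-(13-acetoxytridecyl)-4-methyl-5-oxo-2,5-dihydrofuran-3-carboxylate, via tertiary mesylate 14 (not isolated)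
Conditions: MsCl (2.5 equiv), Et3N (5 equiv), CH2Cl2, 0 °C to rt; cold aq KHSO4 quench
Reagents that add atoms: none
Why: Sulfene-type mesylation of the tertiary alcohol and E1cB elimination across C3–C4, driven by the acidity of C4–H (α to the ester) and by conjugation of the new alkene with both carbonyls, erase both transient centres, while low temperature and a prompt acidic quench protect C5–H.

Step 9
Reactants: 15 tert-butyl (2R)-2-(13-acetoxytridecyl)-4-methyl-5-oxo-2,5-dihydrofuran-3-carboxylate
Product: 16 (2R)-2-(13-acetoxytridecyl)-4-methyl-5-oxo-2,5-dihydrofuran-3-carboxylic acid (target)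
Conditions: TFA–CH2Cl2 (1:4), 0 °C to rt
Reagents that add atoms: none
Why: Acidolysis of the tert-butyl ester through the tert-butyl cation, lost as isobutene, leaves the primary acetate, the butenolide and the C5 stereocentre untouched.

**Compound list**

1 | 1,14-tetradecanediol | OCCCCCCCCCCCCCCO | starting material
2 | 14-(benzyloxy)tetradecan-1-ol | OCCCCCCCCCCCCCCOCc1ccccc1 | intermediate
3 | 14-(benzyloxy)tetradecanoic acid | OC(=O)CCCCCCCCCCCCCOCc1ccccc1 | intermediate
4 | Meldrum's acid (2,2-dimethyl-1,3-dioxane-4,6-dione) | CC1(C)OC(=O)CC(=O)O1 | starting material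
5 | 5-[14-(benzyloxy)-1-hydroxytetradecylidene]-2,2-dimethyl-1,3-dioxane-4,6-dione (acyl Meldrum's acid, not isolated) | CC1(C)OC(=O)C(=C(O)CCCCCCCCCCCCCOCc2ccccc2)C(=O)O1 | intermediate
6 | tert-butyl 16-(benzyloxy)-3-oxohexadecanoate | CC(C)(C)OC(=O)CC(=O)CCCCCCCCCCCCCOCc1ccccc1 | intermediate
7 | tert-butyl (R)-16-(benzyloxy)-3-hydroxyhexadecanoate | C(c1ccccc1)OCCCCCCCCCCCCC[C@@H](O)CC(=O)OC(C)(C)C | intermediate
8 | ethyl pyruvate | CC(=O)C(=O)OCC | starting material
9 | dilithium (R)-16-(benzyloxy)-1-tert-butoxyhexadec-1-ene-1,3-diolate (chelated alkoxide enolate of 7, not isolated) | C(c1ccccc1)OCCCCCCCCCCCCC[C@@H]([O-])/C=C(\[O-])OC(C)(C)C.[Li+].[Li+] | intermediate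
10 | dilithium dialkoxide of 1-tert-butyl 4-ethyl (2S)-2-[(1R)-14-(benzyloxy)-1-hydroxytetradecyl]-3-hydroxy-3-methylbutanedioate (open aldolate, not isolated) | C(c1ccccc1)OCCCCCCCCCCCCC[C@@H]([O-])[C@H](C(=O)OC(C)(C)C)C(C)([O-])C(=O)OCC.[Li+].[Li+] | intermediate
11 | tert-butyl (2R,3S)-2-[13-(benzyloxy)tridecyl]-4-hydroxy-4-methyl-5-oxooxolane-3-carboxylate (chain and ester cis, both epimers at the carbinol carbon) | C(c1ccccc1)OCCCCCCCCCCCCC[C@H]1OC(=O)C(C)(O)[C@H]1C(=O)OC(C)(C)C | intermediate
12 | tert-butyl (2R,3S)-4-hydroxy-2-(13-hydroxytridecyl)-4-methyl-5-oxooxolane-3-carboxylate | OCCCCCCCCCCCCC[C@H]1OC(=O)C(C)(O)[C@H]1C(=O)OC(C)(C)C | intermediate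
13 | tert-butyl (2R,3S)-2-(13-acetoxytridecyl)-4-hydroxy-4-methyl-5-oxooxolane-3-carboxylate | CC(=O)OCCCCCCCCCCCCC[C@H]1OC(=O)C(C)(O)[C@H]1C(=O)OC(C)(C)C | intermediate
14 | tert-butyl (2R,3S)-2-(13-acetoxytridecyl)-4-methyl-4-(methylsulfonyloxy)-5-oxooxolane-3-carboxylate (not isolated) | CC(=O)OCCCCCCCCCCCCC[C@H]1OC(=O)C(C)(OS(C)(=O)=O)[C@H]1C(=O)OC(C)(C)C | intermediate
15 | tert-butyl (2R)-2-(13-acetoxytridecyl)-4-methyl-5-oxo-2,5-dihydrofuran-3-carboxylate | CC(=O)OCCCCCCCCCCCCC[C@H]1OC(=O)C(C)=C1C(=O)OC(C)(C)C | intermediate
16 | (2R)-2-(13-acetoxytridecyl)-4-methyl-5-oxo-2,5-dihydrofuran-3-carboxylic acid | CC(=O)OCCCCCCCCCCCCC[C@H]1OC(=O)C(C)=C1C(=O)O | target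

**Step count and risks**

Total step count: 9. Longest linear sequence: 9 steps (1 to 16).

Steps most likely to fail:

Step 5. The dianion may act as a base toward the pyruvate methyl group instead of adding to the ketone, and the resulting pyruvate enolate would then self-condense. The tertiary aldolate may also revert by retro-aldol cleavage before the ring closes, or the closed lactone may be opened again by base-induced β-elimination at C4–C5. The fallback sets out from 7 and comes back at 11, replacing the basic aldol by a Lewis-acid Mukaiyama aldol in which no base is present to enolise the pyruvate. Compound 7 is treated with LiN(iPr)2 (2.2 equiv) and Me3SiCl in THF at −78 °C to give the bis-silylated ketene acetal (R)-16-(benzyloxy)-1-tert-butoxy-1,3-bis(trimethylsilyloxy)hexadec-1-ene F1. F1 is added to 8 precomplexed with TiCl4 in CH2Cl2 at −78 °C, where the chelated α-keto ester should react only at the ketone. Aqueous work-up removes the silyl groups and should give the open hydroxy diester 1-tert-butyl 4-ethyl 2-[(1R)-14-(benzyloxy)-1-hydroxytetradecyl]-3-hydroxy-3-methylbutanedioate F2. F2 is closed with catalytic pyridinium p-toluenesulfonate in toluene at 60 °C, with loss of ethanol, to 11. Here 11 is obtained as a mixture at both transient centres, all of which converge on 15 in step 8.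

Step 8. The amine may reversibly remove the γ-proton at C5 of the newly formed butenolide, which would pass through an achiral 2-oxidofuran and erode the only stereocentre. Elimination may also be slow or run toward the methyl group. The fallback sets out from 13 and comes back at 15 without any amine base. Compound 13 is dehydrated with Martin sulfurane, Ph2S[OC(CF3)2Ph]2, in CH2Cl2 at 0 °C to rt (alkoxysulfonium elimination). This should give 15 together with its exocyclic isomer tert-butyl (2R)-2-(13-acetoxytridecyl)-4-methylidene-5-oxooxolane-3-carboxylate F3. F3 is then moved into conjugation with catalytic RhCl3·3H2O in ethanol at 70 °C (rhodium hydride addition–elimination), which does not touch C5–H, to give 15.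

Step 3. Capture of the acylketene by the hindered tert-butanol may be slow, which would allow ketene dimerisation or hydrolysis and decarboxylation to the methyl ketone. The fallback sets out from 3 and comes back at 6 through a decarboxylative Claisen condensation. Compound 3 is activated with 1,1'-carbonyldiimidazole in THF to give the acyl imidazolide 1-[14-(benzyloxy)tetradecanoyl]imidazole F4. F4 is treated with the magnesium salt of mono-tert-butyl malonate, Mg(O2CCH2CO2tBu)2, at rt to give the acylated half-ester 16-(benzyloxy)-2-(tert-butoxycarbonyl)-3-oxohexadecanoic acid F5. F5 should lose CO2 on acidic work-up to give 6.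

**Further compounds**

F1 | step 5 | (R)-16-(benzyloxy)-1-tert-butoxy-1,3-bis(trimethylsilyloxy)hexadec-1-ene | C(c1ccccc1)OCCCCCCCCCCCCC[C@@H](O[Si](C)(C)C)C=C(O[Si](C)(C)C)OC(C)(C)C
F2 | step 5 | 1-tert-butyl 4-ethyl 2-[(1R)-14-(benzyloxy)-1-hydroxytetradecyl]-3-hydroxy-3-methylbutanedioate (diastereomer mixture) | C(c1ccccc1)OCCCCCCCCCCCCC[C@@H](O)C(C(=O)OC(C)(C)C)C(C)(O)C(=O)OCC
F3 | step 8 | tert-butyl (2R)-2-(13-acetoxytridecyl)-4-methylidene-5-oxooxolane-3-carboxylate | CC(=O)OCCCCCCCCCCCCC[C@H]1OC(=O)C(=C)C1C(=O)OC(C)(C)C
F4 | step 3 | 1-[14-(benzyloxy)tetradecanoyl]imidazole | O=C(CCCCCCCCCCCCCOCc1ccccc1)n1ccnc1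
F5 | step 3 | 16-(benzyloxy)-2-(tert-butoxycarbonyl)-3-oxohexadecanoic acid | OC(=O)C(C(=O)OC(C)(C)C)C(=O)CCCCCCCCCCCCCOCc1ccccc1
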